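**Retrosynthetic overview**
1. The target 19 comes from its 3'-O-MOM ether 18 by acetal cleavage, and 18 comes from the bis(1,1-dimethylallyl) ether 16 by a double aromatic Claisen rearrangement.
2. The strategy rests on one feature: each prenyl CH2 sits on a ring carbon adjacent to a phenol-bearing carbon (C8 beside C7–OH on ring A, C5' beside C4'–OH on ring B), the pattern an O→C [3,3] shift of a 1,1-dimethylallyl aryl ether leaves behind.
3. Ether 16 is made from diphenol 12 and the tertiary allylic carbonate 15 by Pd-catalysed O-allylation; 12 comes from the dibenzyl ether 11 by hydrogenolysis, before any alkene is present.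
4. Flavanone 11 is made from 7-benzyloxychromone 2 and arylboronic acid 10 by Rh-catalysed asymmetric 1,4-addition, which forms C2–C1' and sets C2 as S; 10 is made from 5-bromosalicylaldehyde 3 (benzylation, Dakin oxidation, MOM ether, borylation).
5. Ring order: no ring is built in the route. Rings A and C arrive with 7-hydroxychromone 1 (C2=C3 is saturated in the arylation) and ring B arrives with 3.

Key step: step 10

Remark 1: O7 and O4' carry benzyl rather than silyl groups, because a silyl group on O4' would sit beside a free phenoxide after the Dakin step and could migrate between the two catechol oxygens; both benzyl groups leave in one hydrogenolysis.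
Remark 2: The ligand antipode in step 6 is the one that delivers the aryl group to the Re face of chromone C2 (2S). The cyclic-enone model for Rh/biaryl bisphosphines predicts the (S)-ligand; a trial on unsubstituted chromone is to confirm the sense, and the other antipode is used if needed.
Remark 3: The two rearrangements in step 10 are independent; intermediate 17 is drawn for the case that the B-ring ether reacts first, and the other order leads to the same product.

**Route**

Step 1
Reactants: 1 7-hydroxychromone
Product: 2 7-(benzyloxy)-4H-chromen-4-one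
Conditions: BnBr, K2CO3, acetone, reflux
Reagents that add atoms: benzyl bromide, BrCc1ccccc1
Why: Williamson ether synthesis on the acidic 7-OH; the mild carbonate base should leave the pyranone ring intact and the benzyl ether tolerates the rhodium step.

Step 2
Reactants: 3 5-bromosalicylaldehyde
Product: 4 2-(benzyloxy)-5-bromobenzaldehyde
Conditions: BnBr, K2CO3, DMF, rt
Reagents that add atoms: benzyl bromide, BrCc1ccccc1
Why: Williamson benzylation of the phenol, which lies para to bromine and becomes O4' of ring B.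

Step 3
Reactants: 4 2-(benzyloxy)-5-bromobenzaldehyde
Product: 6 2-(benzyloxy)-5-bromophenol, via aryl formate 5 (not isolated)
Conditions: mCPBA, CH2Cl2, rt; aq. NaHCO3 wash; then K2CO3 (cat.), MeOH, rt
Reagents that add atoms: meta-chloroperoxybenzoic acid, OOC(=O)c1cccc(Cl)c1
Why: Dakin-type Baeyer–Villiger oxidation, in which the electron-rich ortho-alkoxyaryl group migrates to give the formate that methanol then cleaves; the former formyl carbon (meta to Br) thus becomes O3', already differentiated from O4'.

Step 4
Reactants: 6 2-(benzyloxy)-5-bromophenol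
Product: 7 1-(benzyloxy)-4-bromo-2-(methoxymethoxy)benzene
Conditions: MOMCl, iPr2NEt, CH2Cl2, 0 °C to rt
Reagents that add atoms: chloromethyl methyl ether, COCCl
Why: O-alkylation of the phenol to the MOM acetal, a group that does not migrate and survives organolithium, rhodium, hydrogenolysis and palladium conditions.

Step 5
Reactants: 7 1-(benzyloxy)-4-bromo-2-(methoxymethoxy)benzene
Product: 10 [4-(benzyloxy)-3-(methoxymethoxy)phenyl]boronic acid, via aryllithium 8 (not isolated), via lithium aryltriisopropoxyborate 9 (not isolated)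
Conditions: n-BuLi, THF, −78 °C; B(OiPr)3, −78 °C to rt; aq. NH4Cl
Reagents that add atoms: triisopropyl borate, CC(C)OB(OC(C)C)OC(C)C; water, O
Why: Bromine–lithium exchange at −78 °C outruns ortho-lithiation beside OMOM and benzylic deprotonation, and borate trapping followed by near-neutral hydrolysis should give the boronic acid with the MOM group intact.

Step 6
Reactants: 2 7-(benzyloxy)-4H-chromen-4-one; 10 [4-(benzyloxy)-3-(methoxymethoxy)phenyl]boronic acid
Product: 11 (2S)-7-(benzyloxy)-2-[4-(benzyloxy)-3-(methoxymethoxy)phenyl]-2,3-dihydro-4H-chromen-4-one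
Conditions: 10 (3 equiv), [Rh(OH)((S)-MeO-F12-BIPHEP)]2 (3 mol% Rh), PhMe/H2O, 30 °C
Reagents that add atoms: none
Why: Hayashi–Miyaura rhodium-catalysed asymmetric 1,4-addition of an arylboronic acid to a chromone (transmetalation, enantioface-selective insertion of C2=C3 into Rh–aryl, protonolysis of the rhodium enolate); the chiral bisphosphine sets C2 as S by aryl delivery to the Re face, and the base-free medium should suppress ring opening to the chalcone.

Step 7
Reactants: 11 (2S)-7-(benzyloxy)-2-[4-(benzyloxy)-3-(methoxymethoxy)phenyl]-2,3-dihydro-4H-chromen-4-one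
Product: 12 (2S)-7-hydroxy-2-[4-hydroxy-3-(methoxymethoxy)phenyl]-2,3-dihydro-4H-chromen-4-one
Conditions: H2 (1 atm), 10% Pd/C, EtOAc/MeOH, rt, stopped at full conversion
Reagents that add atoms: none
Why: Catalytic hydrogenolysis of both benzyl ethers under neutral conditions, placed before any alkene exists; the MOM acetal, the electron-rich aryl ketone and C2 should be unaffected at 1 atm.

Step 8
Reactants: 13 2-methylbut-3-en-2-ol
Product: 15 tert-butyl 2-methylbut-3-en-2-yl carbonate, via lithium 2-methylbut-3-en-2-olate 14 (not isolated)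
Conditions: n-BuLi, THF, 0 °C; Boc2O, 0 °C to rt; H2O
Reagents that add atoms: di-tert-butyl dicarbonate, CC(C)(C)OC(=O)OC(=O)OC(C)(C)C
Why: Acylation of the tertiary lithium alkoxide with Boc2O gives the mixed carbonate that Pd(0) ionises readily.

Step 9
Reactants: 12 (2S)-7-hydroxy-2-[4-hydroxy-3-(methoxymethoxy)phenyl]-2,3-dihydro-4H-chromen-4-one; 15 tert-butyl 2-methylbut-3-en-2-yl carbonate
Product: 16 (2S)-2-{3-(methoxymethoxy)-4-[(2-methylbut-3-en-2-yl)oxy]phenyl}-7-[(2-methylbut-3-en-2-yl)oxy]-2,3-dihydro-4H-chromen-4-one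
Conditions: 15 (3 equiv), Pd(PPh3)4 (5 mol%), THF, 0 °C, short reaction time
Reagents that add atoms: none
Why: Tsuji–Trost O-allylation, in which Pd(0) ionises the carbonate to a π-(1,1-dimethylallyl)palladium cation and tert-butoxide (after loss of CO2), and each phenoxide attacks the more substituted allyl terminus under kinetic control to give the tertiary ether; O3' is blocked by MOM and the base is only transient, so C2 should not epimerise.

Step 10
Reactants: 16 (2S)-2-{3-(methoxymethoxy)-4-[(2-methylbut-3-en-2-yl)oxy]phenyl}-7-[(2-methylbut-3-en-2-yl)oxy]-2,3-dihydro-4H-chromen-4-one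
Product: 18 (2S)-7-hydroxy-2-[4-hydroxy-3-(methoxymethoxy)-5-(3-methylbut-2-en-1-yl)phenyl]-8-(3-methylbut-2-en-1-yl)-2,3-dihydro-4H-chromen-4-one, via mono-rearranged ether 17 (not isolated)
Conditions: Eu(fod)3 (10 mol%), PhMe, 80 °C, Ar
Reagents that add atoms: none
Why: Each aryl 1,1-dimethylallyl ether undergoes a concerted [3,3]-sigmatropic shift through a chair transition state, assisted by Eu(III) coordination at the ether oxygen, so that the terminal CH2 bonds to the ortho carbon as the O–CMe2 bond breaks, and tautomerisation of the cyclohexadienone restores the phenol and leaves the trisubstituted prenyl double bond. The closest known reaction type is the aromatic Claisen rearrangement of 1,1-dimethylallyl aryl ethers to ortho-prenylphenols, as used for prenylated coumarins, chromones and flavonoids. No ring is closed and no stereocentre is created; the step forms C8–CH2 and C5'–CH2 and frees the 7- and 4'-hydroxyls. On ring B only C5' can accept the allyl unit, because a shift to C3' gives a dienone that cannot tautomerise (C3' carries OMOM) and can only revert. On ring A the step needs C8 over C6, which rests on the preference of 7-allyloxy benzopyranones and related 4-allyloxy aryl ketones for the carbon flanked by O7 and O1 (bond fixation), with the 6-prenyl isomer expected as a minor, separable by-product. C2 should stay S because the medium is neutral and the temperature is well below that at which the flavanone opens to the chalcone.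

Step 11
Reactants: 18 (2S)-7-hydroxy-2-[4-hydroxy-3-(methoxymethoxy)-5-(3-methylbut-2-en-1-yl)phenyl]-8-(3-methylbut-2-en-1-yl)-2,3-dihydro-4H-chromen-4-one
Product: 19 (2S)-2-[3,4-dihydroxy-5-(3-methylbut-2-en-1-yl)phenyl]-7-hydroxy-8-(3-methylbut-2-en-1-yl)-2,3-dihydro-4H-chromen-4-one
Conditions: 3 M HCl (cat.), MeOH, 40 °C, stopped at full conversion
Reagents that add atoms: none
Why: Acid-catalysed acetal exchange with methanol removes the single MOM group; the low temperature and short time are chosen so that addition of the ortho phenols to the prenyl double bonds stays slow.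

**Compound list**
1 | 7-hydroxychromone | O=c1ccoc2cc(O)ccc12 | starting material
2 | 7-(benzyloxy)-4H-chromen-4-one | O=c1ccoc2cc(OCc3ccccc3)ccc12 | intermediate
3 | 5-bromosalicylaldehyde | O=Cc1cc(Br)ccc1O | starting material
4 | 2-(benzyloxy)-5-bromobenzaldehyde | O=Cc1cc(Br)ccc1OCc1ccccc1 | intermediate
5 | 2-(benzyloxy)-5-bromophenyl formate | O=COc1cc(Br)ccc1OCc1ccccc1 | intermediate
6 | 2-(benzyloxy)-5-bromophenol | Oc1cc(Br)ccc1OCc1ccccc1 | intermediate
7 | 1-(benzyloxy)-4-bromo-2-(methoxymethoxy)benzene | COCOc1cc(Br)ccc1OCc1ccccc1 | intermediate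
8 | [4-(benzyloxy)-3-(methoxymethoxy)phenyl]lithium | [Li]c1ccc(OCc2ccccc2)c(OCOC)c1 | intermediate
9 | lithium [4-(benzyloxy)-3-(methoxymethoxy)phenyl]triisopropoxyborate | [Li+].CC(C)O[B-](OC(C)C)(OC(C)C)c1ccc(OCc2ccccc2)c(OCOC)c1 | intermediate
10 | [4-(benzyloxy)-3-(methoxymethoxy)phenyl]boronic acid | COCOc1cc(B(O)O)ccc1OCc1ccccc1 | intermediate
11 | (2S)-7-(benzyloxy)-2-[4-(benzyloxy)-3-(methoxymethoxy)phenyl]-2,3-dihydro-4H-chromen-4-one | COCOc1cc([C@@H]2CC(=O)c3ccc(OCc4ccccc4)cc3O2)ccc1OCc1ccccc1 | intermediate
12 | (2S)-7-hydroxy-2-[4-hydroxy-3-(methoxymethoxy)phenyl]-2,3-dihydro-4H-chromen-4-one | COCOc1cc([C@@H]2CC(=O)c3ccc(O)cc3O2)ccc1O | intermediate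
13 | 2-methylbut-3-en-2-ol | CC(C)(O)C=C | starting material
14 | lithium 2-methylbut-3-en-2-olate | [Li+].CC(C)([O-])C=C | intermediate
15 | tert-butyl 2-methylbut-3-en-2-yl carbonate | C=CC(C)(C)OC(=O)OC(C)(C)C | intermediate
16 | (2S)-2-{3-(methoxymethoxy)-4-[(2-methylbut-3-en-2-yl)oxy]phenyl}-7-[(2-methylbut-3-en-2-yl)oxy]-2,3-dihydro-4H-chromen-4-one | C=CC(C)(C)Oc1ccc([C@@H]2CC(=O)c3ccc(OC(C)(C)C=C)cc3O2)cc1OCOC | intermediate
17 | (2S)-2-[4-hydroxy-3-(methoxymethoxy)-5-(3-methylbut-2-en-1-yl)phenyl]-7-[(2-methylbut-3-en-2-yl)oxy]-2,3-dihydro-4H-chromen-4-one | CC(C)=CCc1cc([C@@H]2CC(=O)c3ccc(OC(C)(C)C=C)cc3O2)cc(OCOC)c1O | intermediate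
18 | (2S)-7-hydroxy-2-[4-hydroxy-3-(methoxymethoxy)-5-(3-methylbut-2-en-1-yl)phenyl]-8-(3-methylbut-2-en-1-yl)-2,3-dihydro-4H-chromen-4-one | CC(C)=CCc1cc([C@@H]2CC(=O)c3ccc(O)c(CC=C(C)C)c3O2)cc(OCOC)c1O | intermediate
19 | (2S)-2-[3,4-dihydroxy-5-(3-methylbut-2-en-1-yl)phenyl]-7-hydroxy-8-(3-methylbut-2-en-1-yl)-2,3-dihydro-4H-chromen-4-one | CC(C)=CCc1cc([C@@H]2CC(=O)c3ccc(O)c(CC=C(C)C)c3O2)cc(O)c1O | target

**Step count**
Total: 11 steps. Longest linear sequence: 9 steps (steps 2, 3, 4, 5, 6, 7, 9, 10, 11, from 5-bromosalicylaldehyde).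

**Steps most likely to fail**

Step 10 (double Claisen rearrangement). The A-ring allyl unit may migrate to C6 instead of C8, or a tertiary allyl group may be lost by ionisation before it rearranges. Fallback, from 12 back to 18: diphenol 12 is iodinated at the two free positions ortho to its phenols with N-iodosuccinimide (DMF, 0 °C) to give (2S)-7-hydroxy-2-[4-hydroxy-3-iodo-5-(methoxymethoxy)phenyl]-8-iodo-2,3-dihydro-4H-chromen-4-one F1, whose regiochemistry can be assigned and purified before the prenyl groups are committed. A twofold Stille coupling with tributyl(3-methylbut-2-en-1-yl)stannane (Pd(PPh3)4, DMF, 90 °C, neutral) then attaches both prenyl groups and returns to 18.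

Step 6 (asymmetric arylation). The electron-rich 7-alkoxychromone may react slowly while the boronic acid protodeboronates, or enantiopurity may erode through ring opening to the chalcone. Fallback, from 7 back to 11: bromide 7 is converted by bromine–lithium exchange and DMF quench into 4-(benzyloxy)-3-(methoxymethoxy)benzaldehyde F2. Claisen–Schmidt condensation with commercial 1-[4-(benzyloxy)-2-hydroxyphenyl]ethanone (CC(=O)c1ccc(OCc2ccccc2)cc1O; KOH, EtOH, rt) gives (E)-1-[4-(benzyloxy)-2-hydroxyphenyl]-3-[4-(benzyloxy)-3-(methoxymethoxy)phenyl]prop-2-en-1-one F3. Oxa-Michael cyclisation (NaOAc, EtOH, reflux) gives racemic 7-(benzyloxy)-2-[4-(benzyloxy)-3-(methoxymethoxy)phenyl]-2,3-dihydro-4H-chromen-4-one F4, and preparative HPLC on a chiral stationary phase supplies the S enantiomer 11. Steps 1 and 5 are then not needed.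

Step 11 (MOM removal). The 7- and 4'-hydroxyls may add to the adjacent prenyl double bonds under acid, giving dimethylchromans in competition with acetal cleavage. Fallback, from 18 back to 19: both phenols of 18 are acetylated (Ac2O, pyridine) to (2S)-7-acetoxy-2-[4-acetoxy-3-(methoxymethoxy)-5-(3-methylbut-2-en-1-yl)phenyl]-8-(3-methylbut-2-en-1-yl)-2,3-dihydro-4H-chromen-4-one F5, so that no phenol can cyclise. The MOM ether is then cleaved without protic acid (TMSOTf, 2,2'-bipyridyl, CH2Cl2, 0 °C; then H2O) to the 3'-phenol diacetate F6; an acetyl shift between O3' and O4' would be of no consequence. Brief methanolysis (K2CO3 cat., MeOH, 0 °C) removes both acetates and gives 19.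

**Further compounds**
F1 | step 10 | (2S)-7-hydroxy-2-[4-hydroxy-3-iodo-5-(methoxymethoxy)phenyl]-8-iodo-2,3-dihydro-4H-chromen-4-one | COCOc1cc([C@@H]2CC(=O)c3ccc(O)c(I)c3O2)cc(I)c1O
F2 | step 6 | 4-(benzyloxy)-3-(methoxymethoxy)benzaldehyde | COCOc1cc(C=O)ccc1OCc1ccccc1
F3 | step 6 | (E)-1-[4-(benzyloxy)-2-hydroxyphenyl]-3-[4-(benzyloxy)-3-(methoxymethoxy)phenyl]prop-2-en-1-one | COCOc1cc(/C=C/C(=O)c2ccc(OCc3ccccc3)cc2O)ccc1OCc1ccccc1
F4 | step 6 | racemic 7-(benzyloxy)-2-[4-(benzyloxy)-3-(methoxymethoxy)phenyl]-2,3-dihydro-4H-chromen-4-one | COCOc1cc(C2CC(=O)c3ccc(OCc4ccccc4)cc3O2)ccc1OCc1ccccc1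
F5 | step 11 | (2S)-7-acetoxy-2-[4-acetoxy-3-(methoxymethoxy)-5-(3-methylbut-2-en-1-yl)phenyl]-8-(3-methylbut-2-en-1-yl)-2,3-dihydro-4H-chromen-4-one | CC(C)=CCc1cc([C@@H]2CC(=O)c3ccc(OC(C)=O)c(CC=C(C)C)c3O2)cc(OCOC)c1OC(C)=O
F6 | step 11 | (2S)-7-acetoxy-2-[4-acetoxy-3-hydroxy-5-(3-methylbut-2-en-1-yl)phenyl]-8-(3-methylbut-2-en-1-yl)-2,3-dihydro-4H-chromen-4-one | CC(C)=CCc1cc([C@@H]2CC(=O)c3ccc(OC(C)=O)c(CC=C(C)C)c3O2)cc(O)c1OC(C)=O
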